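What stands in the alder flask at 12 min, and which option adds most target?

common to all: substrate 0.074 M

| run | coupling partner | temperature | remark | time |
|---|---|---|---|---|
| alder | 0.0814 M | −20 °C | the very flask that is asked about, followed so far |  |
| oak | 0.055 M | −35 °C | run made earlier |  |
| flask | 0.0814 M | −20 °C |  | 12 min |

| run | time / min | target / % | substrate / % |
|---|---|---|---|
| alder | 0.833 | 12.0 | 84.9 |
| alder | 1.33 | 21.7 | 76.5 |
| alder | 2.00 | 23.7 | 67.3 |
| alder | 2.50 | 31.2 | 60.1 |
| alder | 4.00 | 40.6 | 45.4 |
| alder | 6.00 | 45.8 | 33.0 |
| alder | 10.0 | 48.5 | 16.4 |
| oak | 1.33 | 4.0 | 96.2 |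
| oak | 3.00 | 6.3 | 91.7 |
| oak | 4.00 | 8.1 | 89.6 |
| oak | 6.00 | 12.7 | 82.5 |
| oak | 8.00 | 17.2 | 78.5 |
| oak | 10.0 | 17.4 | 74.9 |

(each reading ± 1 percentage point)

- teal: at 12 min add coupling partner, 50.0% of the amount charged, then wait 6.0 min
- red: at 12 min raise the temperature by 20 K, then wait 6.0 min
- amber: at 12 min take out 90% of the target then present, then wait 6.0 min
- violet: change nothing and wait 6.0 min more

- target taken out counts as made
- the earlier runs were read with a standard deviation of 1 percentage point
- additions bring no volume worth counting

1. target, in percent of the substrate first charged, at 12 min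
2. which option adds most target ("none" when 2 percentage points or less is all one gets) (teal / red / amber / violet / none)
3. target present, with what was taken out counted in, in percent of the substrate first charged, after teal
4. target present, with what was taken out counted in, in percent of the substrate first charged, after amber

Minutes of the meeting on the alder flask, with amounts as fractions of the charge.

The first speaker said that substrate in alder falls roughly exponentially, as a step without the coupling partner would show. She proposed one number, the loss constant, the first-order constant of substrate loss read between alder's first and last readings: 0.179 min⁻¹. The forecast's own figure, about 0.19/min, differs from hers. Her constant leaves 11.6% of the substrate at 12 min, and she took that as what fresh conversion can still supply.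

The second speaker read the same constant from oak, 0.0289 min⁻¹. He argued that, if the partner does not enter, the step from −35 °C to −20 °C multiplies the constant by 6.21.

The third speaker noted that in alder at 10.0 min the readings of target and substrate together leave 35.1% of the charge elsewhere.

The forecast was then entered: 47% at 12 min, amber as best, 35.5% after teal and 50.2% after amber. Of red it said: “Heating speeds the loss too.”

The flask gives 47.5% at 12 min, 45.1% after teal and 59.1% after amber. The best option is red, which adds 31 percentage points against 12 points from amber.

    substrate ⇌ tight pair (K = 0.00150, k = 0.224 min⁻¹, Ea = 68.0 kJ mol⁻¹, ΔH = 3.00 kJ mol⁻¹)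
    tight pair ⇌ loose pair (K = 0.0630, k = 1470 min⁻¹, Ea = 59.0 kJ mol⁻¹, ΔH = −44.0 kJ mol⁻¹)
    coupling partner + tight pair → target (k = 10700 M⁻¹ min⁻¹, Ea = 42.0 kJ mol⁻¹)
    coupling partner + loose pair → isomer of the product A (k = 4980 M⁻¹ min⁻¹, Ea = 39.0 kJ mol⁻¹)
    2 substrate → homo dimer (k = 0.137 M⁻¹ min⁻¹, Ea = 65.0 kJ mol⁻¹)
    target ⇌ isomer of the product B (K = 1.40, k = 0.0920 min⁻¹, Ea = 80.0 kJ mol⁻¹, ΔH = −61.0 kJ mol⁻¹)
    (constants at −20 °C)

The loss constant held on this flask: the reckoned 11.6% stands beside 13.0% computed at 12.0 min. Red's gain of 31 points is larger than that remaining substrate, so part of it must come from material already converted, and isomer of the product B holds 32.0% at that moment. The run without the step between target and that isomer gains 13 points from red, which shows this step to be part of the gain. The same step is the main reason that target stands at 47.5% at 12 min and not at the 79.5% of the run without it.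

In a neighbour flask kept at −5 °C, the same factor gives a constant of 1.11 min⁻¹ and leaves <0.001% of the substrate, hardly any. Computed, that neighbour flask holds 0.14% substrate and 73.1% target.

(The data were generated by integration for substances that don't exist, noise included.)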